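## The problem

The target is a monocyclic lignan built on an oxolane (tetrahydrofuran). In the discussion the ring atoms are numbered O1, C2, C3, C4, C5; compound names follow the usual nomenclature rules. C2 and C5 are unsubstituted methylenes. C3 carries a (4-hydroxy-3,5-dimethoxyphenyl)hydroxymethyl group and C4, trans to it, a 4-hydroxy-3-methoxybenzyl group. Three contiguous stereocentres have to be set, C3 (S), C4 (S) and the exocyclic carbinol carbon (S), and nothing else in the molecule is stereogenic. The two ring centres can control each other, because trans is the stable arrangement whenever one of them is enolisable, and C3 can control the carbinol by 1,2-induction; the absolute configuration must nevertheless be brought in once from outside. The delicate part is the benzylic alcohol that sits para to a phenol on an electron-rich ring: acid ionises it, base can turn it into a quinone methide, and hydrogenolysis cleaves it. It should therefore be made late, and the phenols should be freed last under nearly neutral conditions. The feature that opens the structure is the pair of methylenes flanking O1, together with a one-carbon branch on C3 and a benzylic carbon on C4. O1–C2–C3 with the branch carbon is an alkoxide tied to an allyl unit, and C4–C5 with the benzylic carbon at the ketone level is an aryl vinyl ketone.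

## Retrosynthesis

**Unmasking, 13 from 12.** No skeletal bond is cut. Both phenols of 13 are carried as tri(propan-2-yl)silyl (TIPS) ethers in 12, so that one buffered fluoride treatment ends the synthesis. Benzyl ethers are ruled out because their hydrogenolysis would also cleave the benzylic C–O bond. What is asked of the forward reaction is only that the phenoxides are never left unprotonated next to the carbinol.

**Carbinol carbon–aryl bond, 12 from 8 and 11.** The bond between the carbinol carbon and the syringyl ring is cut, giving aldehyde 8 and aryllithium 11, which comes from bromide 10 and bromophenol 9. The neighbouring cut, C3–carbinol carbon, would need a nucleophilic C3 without an activating group. Making the carbinol by reduction of the corresponding ketone is also less attractive, since the Felkin–Anh preference of hydride is expected to give the wrong epimer. Addition of the aryl group to the aldehyde has the same facial preference but places the aryl group, not hydrogen, so it should lead to the (S)-carbinol. The precursor 8 has two stereocentres and one aryl ring less.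

**Oxidation-level changes, 8 from 7 from 6.** The aldehyde carbon of 8 is carried as a vinyl group in 7 (C=C cleavage), and the benzylic methylene of 7 as an aryl ketone in 6 (deoxygenation). The vinyl group is chosen because it cannot epimerise C3. While the ketone is present, only C4 is enolisable and can settle trans. The ketone is removed before the aldehyde is made, so that no 1,4-dicarbonyl compound with two enolisable centres ever exists, which could racemise by double epimerisation.

**Ring formation, 6 from 4 and 5.** O1–C5 and C3–C4 are cut together. Carbonate 5 supplies O1, C2, C3 and the vinyl group as an alkoxide-bearing π-allyl palladium unit, and enone 4 supplies C4, C5 and the aroyl group. Against cuts at C2–C3 or at the exocyclic bonds, this one removes the ring and both ring stereocentres in one step. It leads to one racemic commodity chemical and one achiral enone. The forward reaction must form the C3–C4 bond enantioselectively at the substituted allyl terminus, and the alkoxide must add to a singly activated enone faster than the enone oligomerises.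

**Enone, 4 from 3 from 2 from 1.** The bond between the carbinol carbon and the vinyl group is cut: vinyl Grignard addition to silylated vanillin 2 and oxidation of allylic alcohol 3. This is preferred to methylenation of the corresponding acetophenone because each step is clean and the sensitive enone is released by a filtration only. Vanillin 1 is the starting material.

## Roads not taken

**Alternative 1:** The cut is C2–C3. An acyclic syringyl ketone A1, carrying the C4 stereocentre and a methoxymethyl ether on the C5 oxygen, is converted into its enol silane. A silyl triflate Lewis acid ionises the acetal to an oxocarbenium ion, which the enol silane attacks through carbon to give the trans ketone A2.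
- Merits: both aryl groups are in place before the ring closes, no transition metal is needed, the trans relation is secured by the enolisable C3, and no deoxygenation or alkene cleavage follows. In these respects it is better than the chosen plan.
- Weak points: the closure is 5-endo with respect to the O1=C2 π bond of the oxocarbenium ion, a geometrically strained mode. A1 needs its stereocentre from auxiliary-based chemistry over several steps. The carbinol must then come from reduction of A2, where the substrate's own bias is expected to favour the wrong epimer.
- Comparison: the chosen plan sets against the saved redox steps that both ring centres arise in one catalytic step from 4 and 5, and that the carbinol is made by an addition to 8 whose intrinsic preference points the right way.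

**Alternative 2:** The cuts are C3–carbinol carbon and C4–benzyl carbon on a chiral-pool butenolide A3. A lithiated aryl dithiane A4 adds to the β carbon anti to the silyloxymethyl group, and the enolate is benzylated with bromide A5 anti again, giving the all-trans lactone A6.
- Merits: the stereocontrol is substrate-based and very dependable, both aryl units enter in one flask, and the chiral starting material is cheap. In stereochemical certainty this road is better than the chosen one.
- Weak points: A6 is a lactone with one carbon too many. After the key step the lactone must be reduced, the silyloxymethyl carbon excised, the ether ring re-formed, the dithiane removed beside electron-rich arenes, and the resulting ketone reduced against its own facial bias. That is a long tail.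
- Comparison: the chosen plan forms the oxolane directly at the right oxidation level, with O1 between two methylenes, and needs fewer steps after the ring is made. It pays with reliance on a chiral catalyst and an acceptor at the edge of the known scope.

**Alternative 3:** The cuts are C3–C4 and benzyl carbon–aryl. A redox-active ester A7, which already holds the silylated carbinol, gives a C3 radical under nickel/bipyridine catalysis with a metal reductant. The radical closes 5-exo onto the allyl ether, and the exocyclic radical is arylated by aryl iodide A8, giving A9, the tris-silyl ether of 13.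
- Merits: step economy is unmatched, since A9 is one desilylation from the target; the carbinol is set beforehand and no late ketone chemistry is needed. In this respect it is clearly better than the chosen plan.
- Weak points: C3 and C4 are both formed in a radical closure under substrate control alone. The planar C3 radical is guided only by the adjacent silyloxy centre, and hex-5-enyl radicals substituted at the radical carbon generally favour the cis ring product, whereas the target is trans. Up to four diastereomers can form, and arylation of the uncyclised radical competes.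
- Comparison: the chosen plan sets against the shorter sequence catalyst control at C3 and thermodynamic control at C4.

Key step: step 4

## Route

Assumption: the phosphoramidite enantiomer written below is taken to give the S configuration at the vinyl-bearing carbon; if the first run shows the opposite sense, its mirror image is used with no other change.

Abbreviations: TIPS = tri(propan-2-yl)silyl. L* = (11bS)-N,N-bis[(1S)-1-phenylethyl]dinaphtho[2,1-d:1',2'-f][1,3,2]dioxaphosphepin-4-amine, the BINOL-derived phosphoramidite.

Step 1
Reactants: 1 vanillin (4-hydroxy-3-methoxybenzaldehyde)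
Product: 2 3-methoxy-4-(TIPS-oxy)benzaldehyde
Conditions: TIPSCl, imidazole, DMF, 25 °C
Reagents that add atoms: chlorotri(propan-2-yl)silane (TIPSCl), CC(C)[Si](Cl)(C(C)C)C(C)C
Why: Imidazole-promoted silylation of a phenol. The bulky aryl silyl ether should survive Grignard and aryllithium reagents, trifluoroacetic acid and periodate, and falls to fluoride at the end.

Step 2
Reactants: 2 3-methoxy-4-(TIPS-oxy)benzaldehyde
Product: 3 rac-1-[3-methoxy-4-(TIPS-oxy)phenyl]prop-2-en-1-ol
Conditions: CH2=CHMgBr, THF, −78 to 0 °C; aq NH4Cl
Reagents that add atoms: vinylmagnesium bromide, C=C[Mg]Br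
Why: Grignard 1,2-addition to an aromatic aldehyde. The carbinol centre is formed racemic and is erased in step 3.

Step 3
Reactants: 3 rac-1-[3-methoxy-4-(TIPS-oxy)phenyl]prop-2-en-1-ol
Product: 4 1-[3-methoxy-4-(TIPS-oxy)phenyl]prop-2-en-1-one
Conditions: MnO2 (activated, excess), CH2Cl2, 25 °C; filtration, used at once
Reagents that add atoms: none
Why: MnO2 oxidation of an alcohol that is both allylic and benzylic. The neutral heterogeneous conditions and the filtration work-up should spare the polymerisation-prone aryl vinyl ketone.

Step 4
Reactants: 4 1-[3-methoxy-4-(TIPS-oxy)phenyl]prop-2-en-1-one; 5 rac-4-ethenyl-1,3-dioxolan-2-one (vinylethylene carbonate)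
Product: 6 [(3S,4S)-4-ethenyloxolan-3-yl][3-methoxy-4-(TIPS-oxy)phenyl]methanone (aroyl and vinyl groups trans)
Conditions: Pd2(dba)3·CHCl3 (2.5 mol %), L* (10 mol %), THF, 25 °C, 4 added slowly to 5 (1.5 equiv) and catalyst; then anhydrous 1,8-diazabicyclo[5.4.0]undec-7-ene (DBU, 10 mol %), 25 °C
Reagents that add atoms: none
Why: Zerovalent palladium ionises the allylic C–O bond of 5 and CO2 is lost, leaving an alkoxide tethered to a π-allyl complex of divalent palladium; the alkoxide adds to the free β-methylene of 4 (oxa-Michael, O1–C5) and the aryl ketone enolate then attacks the internal allyl terminus (C3–C4), releasing the catalyst. The closest known reaction type is the palladium-catalysed decarboxylative (3+2) annulation of vinylethylene carbonates and vinyl oxiranes with Michael acceptors, α,β-unsaturated ketones included. The oxolane closes in the C–C bond-forming event as a 5-exo allylic alkylation with the vinyl group left outside the ring; the 7-endo alternative at the far terminus is slower. The vinyl-bearing carbon is controlled by the phosphoramidite: the diastereomeric π-allyl complexes from racemic 5 interconvert by π–σ–π isomerisation faster than the enolate attacks, so both enantiomers of 5 should converge on one product (dynamic kinetic asymmetric transformation). The ketone-bearing carbon is enolisable and is brought to the more stable trans arrangement by the DBU treatment, which cannot touch the allylic centre. The step needs branched regioselectivity, secured by the short tether between enolate and allyl unit. It also needs the oxa-Michael addition to outrun enone oligomerisation, which the unhindered β-carbon of 4 and its low stationary concentration should provide.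

Step 5
Reactants: 6 [(3S,4S)-4-ethenyloxolan-3-yl][3-methoxy-4-(TIPS-oxy)phenyl]methanone
Product: 7 (3S,4S)-3-ethenyl-4-{[3-methoxy-4-(TIPS-oxy)phenyl]methyl}oxolane (trans)
Conditions: Et3SiH (5 equiv), CF3CO2H, CH2Cl2, 0 to 25 °C
Reagents that add atoms: none
Why: Ionic hydrogenation of an electron-rich aryl ketone: protonation and two hydride transfers by way of the benzylic cation, which the para silyloxy group stabilises. A monosubstituted alkene is not reduced under these conditions, and excess silane should capture the cation before it can lose the C4 proton, so both ring centres are kept.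

Step 6
Reactants: 7 (3S,4S)-3-ethenyl-4-{[3-methoxy-4-(TIPS-oxy)phenyl]methyl}oxolane
Product: 8 (3S,4S)-4-{[3-methoxy-4-(TIPS-oxy)phenyl]methyl}oxolane-3-carbaldehyde (trans)
Conditions: OsO4 (2 mol %), NaIO4 (4 equiv), 2,6-lutidine, 1,4-dioxane/H2O, 25 °C
Reagents that add atoms: osmium tetroxide, O=[Os](=O)(=O)=O (catalytic; supplies the aldehyde oxygen); sodium periodate, [Na+].[O-]I(=O)(=O)=O (terminal oxidant that restores it)
Why: Lemieux–Johnson oxidation (dihydroxylation and glycol cleavage in one flask), which spares electron-rich arenes better than ozone does. The aldehyde-bearing carbon is already in the stable trans arrangement, so enolisation cannot harm it.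

Step 7
Reactants: 9 4-bromo-2,6-dimethoxyphenol
Product: 10 (4-bromo-2,6-dimethoxyphenoxy)tri(propan-2-yl)silane
Conditions: TIPSCl, imidazole, DMF, 50 °C
Reagents that add atoms: chlorotri(propan-2-yl)silane (TIPSCl), CC(C)[Si](Cl)(C(C)C)C(C)C
Why: Silylation of a hindered phenol. The silyl ether para to bromine cannot migrate to carbon after lithiation and matches the protecting group of the other ring.

Step 8
Reactants: 10 (4-bromo-2,6-dimethoxyphenoxy)tri(propan-2-yl)silane; 8 (3S,4S)-4-{[3-methoxy-4-(TIPS-oxy)phenyl]methyl}oxolane-3-carbaldehyde
Product: 12 (S)-[3,5-dimethoxy-4-(TIPS-oxy)phenyl][(3S,4S)-4-{[3-methoxy-4-(TIPS-oxy)phenyl]methyl}oxolan-3-yl]methanol, via aryllithium 11 (not isolated)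
Conditions: 10, n-BuLi, THF, −78 °C; then 8, −78 °C; aq NH4Cl
Reagents that add atoms: none
Why: Bromine–lithium exchange followed by organolithium 1,2-addition to the aldehyde. The carbinol centre is set by Felkin–Anh 1,2-induction from C3: the branched ring carbon C4 stands anti to the incoming aryl group and C2 lies beside the carbonyl oxygen, the same rotamer that lithium bridging to O1 would hold, so attack past the C3 hydrogen should give the (S)-carbinol. Diastereomeric purity is completed by chromatography.

Step 9
Reactants: 12 (S)-[3,5-dimethoxy-4-(TIPS-oxy)phenyl][(3S,4S)-4-{[3-methoxy-4-(TIPS-oxy)phenyl]methyl}oxolan-3-yl]methanol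
Product: 13 4-[(S)-hydroxy{(3S,4S)-4-[(4-hydroxy-3-methoxyphenyl)methyl]oxolan-3-yl}methyl]-2,6-dimethoxyphenol (CNP0307127.2)
Conditions: Bu4NF (2.5 equiv), AcOH (2.5 equiv), THF, 0 °C
Reagents that add atoms: none
Why: Fluoride-mediated cleavage of both aryl silyl ethers. The acetic acid buffer keeps the liberated phenols protonated, so the para-hydroxybenzylic alcohol should not ionise to a quinone methide, and no stereocentre is touched.

## Compound list

1 | vanillin (4-hydroxy-3-methoxybenzaldehyde) | COc1cc(C=O)ccc1O | starting material
2 | 3-methoxy-4-{[tri(propan-2-yl)silyl]oxy}benzaldehyde | COc1cc(C=O)ccc1O[Si](C(C)C)(C(C)C)C(C)C | intermediate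
3 | rac-1-(3-methoxy-4-{[tri(propan-2-yl)silyl]oxy}phenyl)prop-2-en-1-ol | COc1cc(C(O)C=C)ccc1O[Si](C(C)C)(C(C)C)C(C)C | intermediate
4 | 1-(3-methoxy-4-{[tri(propan-2-yl)silyl]oxy}phenyl)prop-2-en-1-one | COc1cc(C(=O)C=C)ccc1O[Si](C(C)C)(C(C)C)C(C)C | intermediate
5 | rac-4-ethenyl-1,3-dioxolan-2-one (vinylethylene carbonate) | C=CC1COC(=O)O1 | starting material
6 | [(3S,4S)-4-ethenyloxolan-3-yl](3-methoxy-4-{[tri(propan-2-yl)silyl]oxy}phenyl)methanone, trans | COc1cc(C(=O)[C@@H]2COC[C@H]2C=C)ccc1O[Si](C(C)C)(C(C)C)C(C)C | intermediate
7 | (3S,4S)-3-ethenyl-4-[(3-methoxy-4-{[tri(propan-2-yl)silyl]oxy}phenyl)methyl]oxolane, trans | COc1cc(C[C@@H]2COC[C@H]2C=C)ccc1O[Si](C(C)C)(C(C)C)C(C)C | intermediate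
8 | (3S,4S)-4-[(3-methoxy-4-{[tri(propan-2-yl)silyl]oxy}phenyl)methyl]oxolane-3-carbaldehyde, trans | COc1cc(C[C@@H]2COC[C@H]2C=O)ccc1O[Si](C(C)C)(C(C)C)C(C)C | intermediate
9 | 4-bromo-2,6-dimethoxyphenol | COc1cc(Br)cc(OC)c1O | starting material
10 | (4-bromo-2,6-dimethoxyphenoxy)tri(propan-2-yl)silane | COc1cc(Br)cc(OC)c1O[Si](C(C)C)(C(C)C)C(C)C | intermediate
11 | (3,5-dimethoxy-4-{[tri(propan-2-yl)silyl]oxy}phenyl)lithium | COc1cc([Li])cc(OC)c1O[Si](C(C)C)(C(C)C)C(C)C | intermediate (not isolated)
12 | (S)-(3,5-dimethoxy-4-{[tri(propan-2-yl)silyl]oxy}phenyl){(3S,4S)-4-[(3-methoxy-4-{[tri(propan-2-yl)silyl]oxy}phenyl)methyl]oxolan-3-yl}methanol | COc1cc(C[C@@H]2COC[C@H]2[C@H](O)c2cc(OC)c(O[Si](C(C)C)(C(C)C)C(C)C)c(OC)c2)ccc1O[Si](C(C)C)(C(C)C)C(C)C | intermediate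
13 | 4-[(S)-hydroxy{(3S,4S)-4-[(4-hydroxy-3-methoxyphenyl)methyl]oxolan-3-yl}methyl]-2,6-dimethoxyphenol | COc1cc(C[C@@H]2COC[C@H]2[C@H](O)c2cc(OC)c(O)c(OC)c2)ccc1O | target

## Step count and risks

Total step count: 9. Longest linear sequence: 8 steps (steps 1–6, 8 and 9 from vanillin 1); step 7 is the one-step side branch.

**Step 4 (key step).**
- What may go wrong: slow oxa-Michael addition of the palladium-bound alkoxide to an electron-rich, singly activated enone, so that oligomerisation of the enone or unproductive consumption of the carbonate takes over. Enantio-induction may also be insufficient, because the ring-closing allylation involves a conformationally free enolate.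
- Fallback (sets out from 2, returns at 7): 2 is reduced with NaBH4 to the benzylic alcohol F1, which an Appel reaction (CBr4, PPh3) converts into the benzylic bromide F2. (R)-4-Ethenyloxolan-2-one F3 is made by Hayashi–Miyaura conjugate addition of potassium vinyltrifluoroborate to commercial furan-2(5H)-one with Rh(acac)(C2H4)2 and the BINAP enantiomer that delivers the R lactone. Deprotonation of F3 with LiN(SiMe3)2 in THF at −78 °C and alkylation with F2, anti to the vinyl group, should give the trans lactone F4. LiAlH4 opens it to the diol F5, and one-pot monotosylation and ring closure (n-BuLi, TsCl, then n-BuLi) gives 7. This replaces the annulation by a conjugate addition and a trans-selective lactone alkylation, at the cost of about four more steps.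

**Step 5.**
- What may go wrong: loss of the C4 proton from the benzylic cation and re-protonation, which would scramble C4. Partial loss of the aryl silyl ether through a quinone methide is also possible.
- Fallback (sets out from 6, returns at 7): 6 is condensed with 4-methylbenzenesulfonohydrazide to the tosylhydrazone F6, which is reduced with catecholborane and then decomposed with NaOAc·3H2O. Hydride adds to the C=N bond, sulfinate leaves and the diazene loses nitrogen, so the methylene forms without any cation next to C4.

**Step 8.**
- What may go wrong: poor facial selectivity, since the Felkin–Anh bias of aldehydes on five-membered rings can be modest; enolisation of the aldehyde by the aryllithium is a lesser concern.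
- Fallback (sets out from 12 as obtained, returns at 12): the unseparated addition product, 12 together with its carbinol epimer F7, is oxidised with Dess–Martin periodinane to the aryl ketone F8. F8 is then reduced by a Corey–Bakshi–Shibata reduction with BH3·SMe2 and (R)-1-methyl-3,3-diphenyltetrahydro-1H,3H-pyrrolo[1,2-c][1,3,2]oxazaborole, which should deliver the (S)-carbinol 12 with the aryl group as the large substituent. Here the reagent has to override the ketone's own facial preference, so this is the less comfortable way of setting the centre and is held in reserve.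

## Further compounds

F1 | step 4 | (3-methoxy-4-{[tri(propan-2-yl)silyl]oxy}phenyl)methanol | COc1cc(CO)ccc1O[Si](C(C)C)(C(C)C)C(C)C
F2 | step 4 | [4-(bromomethyl)-2-methoxyphenoxy]tri(propan-2-yl)silane | COc1cc(CBr)ccc1O[Si](C(C)C)(C(C)C)C(C)C
F3 | step 4 | (R)-4-ethenyloxolan-2-one | C=C[C@@H]1COC(=O)C1
F4 | step 4 | (3S,4S)-4-ethenyl-3-[(3-methoxy-4-{[tri(propan-2-yl)silyl]oxy}phenyl)methyl]oxolan-2-one | COc1cc(C[C@@H]2C(=O)OC[C@H]2C=C)ccc1O[Si](C(C)C)(C(C)C)C(C)C
F5 | step 4 | (2S,3S)-2-ethenyl-3-[(3-methoxy-4-{[tri(propan-2-yl)silyl]oxy}phenyl)methyl]butane-1,4-diol | COc1cc(C[C@@H]([C@@H](CO)C=C)CO)ccc1O[Si](C(C)C)(C(C)C)C(C)C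
F6 | step 5 | N'-{[(3R,4S)-4-ethenyloxolan-3-yl](3-methoxy-4-{[tri(propan-2-yl)silyl]oxy}phenyl)methylidene}-4-methylbenzenesulfonohydrazide | COc1cc(C(=NNS(=O)(=O)c2ccc(C)cc2)[C@@H]2COC[C@H]2C=C)ccc1O[Si](C(C)C)(C(C)C)C(C)C
F7 | step 8 | (R)-(3,5-dimethoxy-4-{[tri(propan-2-yl)silyl]oxy}phenyl){(3S,4S)-4-[(3-methoxy-4-{[tri(propan-2-yl)silyl]oxy}phenyl)methyl]oxolan-3-yl}methanol | COc1cc(C[C@@H]2COC[C@H]2[C@@H](O)c2cc(OC)c(O[Si](C(C)C)(C(C)C)C(C)C)c(OC)c2)ccc1O[Si](C(C)C)(C(C)C)C(C)C
F8 | step 8 | (3,5-dimethoxy-4-{[tri(propan-2-yl)silyl]oxy}phenyl){(3S,4S)-4-[(3-methoxy-4-{[tri(propan-2-yl)silyl]oxy}phenyl)methyl]oxolan-3-yl}methanone | COc1cc(C[C@@H]2COC[C@H]2C(=O)c2cc(OC)c(O[Si](C(C)C)(C(C)C)C(C)C)c(OC)c2)ccc1O[Si](C(C)C)(C(C)C)C(C)C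
A1 | alternative 1 | (S)-1-(3,5-dimethoxy-4-{[tri(propan-2-yl)silyl]oxy}phenyl)-4-(methoxymethoxy)-3-[(3-methoxy-4-{[tri(propan-2-yl)silyl]oxy}phenyl)methyl]butan-1-one | COc1cc(C[C@@H](CC(=O)c2cc(OC)c(O[Si](C(C)C)(C(C)C)C(C)C)c(OC)c2)COCOC)ccc1O[Si](C(C)C)(C(C)C)C(C)C
A2 | alternative 1 | trans-3-aroyl-4-benzyloxolane, the bis-silyl ketone (same structure as F8) | COc1cc(C[C@@H]2COC[C@H]2C(=O)c2cc(OC)c(O[Si](C(C)C)(C(C)C)C(C)C)c(OC)c2)ccc1O[Si](C(C)C)(C(C)C)C(C)C
A3 | alternative 2 | (S)-5-{[tert-butyl(dimethyl)silyl]oxymethyl}furan-2(5H)-one | O=C1C=C[C@@H](CO[Si](C)(C)C(C)(C)C)O1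
A4 | alternative 2 | 2-(3,5-dimethoxy-4-{[tri(propan-2-yl)silyl]oxy}phenyl)-1,3-dithiane | COc1cc(C2SCCCS2)cc(OC)c1O[Si](C(C)C)(C(C)C)C(C)C
A5 | alternative 2 | [4-(bromomethyl)-2-methoxyphenoxy]tri(propan-2-yl)silane (same structure as F2) | COc1cc(CBr)ccc1O[Si](C(C)C)(C(C)C)C(C)C
A6 | alternative 2 | all-trans α-benzyl-β-(2-aryl-1,3-dithian-2-yl)-γ-(silyloxymethyl)butyrolactone | COc1cc(C[C@@H]2C(=O)O[C@H](CO[Si](C)(C)C(C)(C)C)[C@H]2C3(SCCCS3)c3cc(OC)c(O[Si](C(C)C)(C(C)C)C(C)C)c(OC)c3)ccc1O[Si](C(C)C)(C(C)C)C(C)C
A7 | alternative 3 | 1,3-dioxoisoindolin-2-yl (3S)-3-(3,5-dimethoxy-4-{[tri(propan-2-yl)silyl]oxy}phenyl)-2-[(prop-2-enyloxy)methyl]-3-{[tri(propan-2-yl)silyl]oxy}propanoate, either configuration at the carboxyl-bearing carbon | C=CCOCC(C(=O)ON1C(=O)c2ccccc2C1=O)[C@H](O[Si](C(C)C)(C(C)C)C(C)C)c1cc(OC)c(O[Si](C(C)C)(C(C)C)C(C)C)c(OC)c1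
A8 | alternative 3 | (4-iodo-2-methoxyphenoxy)tri(propan-2-yl)silane | COc1cc(I)ccc1O[Si](C(C)C)(C(C)C)C(C)C
A9 | alternative 3 | tris-TIPS ether of 13 | COc1cc(C[C@@H]2COC[C@H]2[C@H](O[Si](C(C)C)(C(C)C)C(C)C)c2cc(OC)c(O[Si](C(C)C)(C(C)C)C(C)C)c(OC)c2)ccc1O[Si](C(C)C)(C(C)C)C(C)C
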